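**Retrosynthetic overview**
1. Last disconnection: the O–CH3 bond at the ketone-chelated oxygen. The target comes from site-selective O-methylation of a free triphenol, with no protecting groups.
2. Next: the ArCH2–aryl bond at C3 of the ketone ring (the carbon between the two oxygens), made by ortho-quinone methide alkylation with 2-hydroxybenzyl alcohol.
3. Next: the aryl–acyl bond, made by Nencki acylation of resorcinol with 3-phenylpropanoic acid.
4. No ring is formed; all three benzene rings come from the starting materials.

Assumption: the target has no stereocentre (it is achiral), so there is no configuration to set and the compound is made as drawn. Locants C1–C4 refer to the ketone-bearing ring, with the acyl group on C1.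

**Route**

Step 1
Reactants: 1 resorcinol; 2 3-phenylpropanoic acid
Product: 3 1-(2,4-dihydroxyphenyl)-3-phenylpropan-1-one
Conditions: ZnCl2 (1.5 equiv, anhydrous), neat melt, 140 °C, 2 h; then 1 M HCl
Reagents that add atoms: none
Why: Nencki reaction (Friedel–Crafts acylation with a free carboxylic acid activated by ZnCl2), in which the acyl electrophile attacks resorcinol at C4, ortho to one hydroxyl and para to the other, and the new acyl group deactivates the ring so that the reaction stops at the mono-ketone.

Step 2
Reactants: 3 1-(2,4-dihydroxyphenyl)-3-phenylpropan-1-one; 4 2-hydroxybenzyl alcohol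
Product: 6 1-[2,4-dihydroxy-3-(2-hydroxybenzyl)phenyl]-3-phenylpropan-1-one, via ortho-quinone methide 5 (not isolated)
Conditions: 3 (2.0 equiv), KOH (3.0 equiv), H2O, 95 °C, slow addition of 4 (1.0 equiv) over 6 h, then 12 h; 1 M HCl; excess 3 recovered
Reagents that add atoms: none
Why: Base-mediated ortho-quinone methide alkylation (the reaction type that builds methylene bridges in resole chemistry), in which the phenoxide of 4 expels hydroxide to give 5 and the 4-phenoxide of 3 adds to it in a Michael-type C-alkylation at C3, the position between the two oxygens that is favoured for C-alkylation of 2,4-dihydroxyaryl ketones whose 2-OH is chelated to the carbonyl (bond fixation), while O-alkylation is reversible and the excess of 3 holds back self-condensation of 4 and double alkylation.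

Step 3
Reactants: 6 1-[2,4-dihydroxy-3-(2-hydroxybenzyl)phenyl]-3-phenylpropan-1-one
Product: 8 1-[4-hydroxy-3-(2-hydroxybenzyl)-2-methoxyphenyl]-3-phenylpropan-1-one, via chelate Cu(OAc)(C22H19O4) 7 (not isolated)
Conditions: Cu(OAc)2 (2.5 equiv), pyridine (5 equiv), 4 Å MS, ClCH2CH2Cl, rt, 30 min; then MeB(OH)2 (1.5 equiv, in portions), 60 °C, argon
Reagents that add atoms: methylboronic acid, CB(O)O
Why: Proposed new method: a substrate-chelate-directed Chan–Lam O-methylation, in which only the ketone-flanked 2-OH of the three phenols can bind divalent copper as a six-membered O,O-chelate (7), so that this otherwise least acidic and least nucleophilic hydroxyl is the one deprotonated and held on the metal under weak-base conditions that leave the two non-chelating phenols largely protonated, after which methyl transfer from boron to the chelated copper, one-electron oxidation by a second Cu(OAc)2 to a trivalent methylcopper phenolate and C(sp3)–O reductive elimination form the O–CH3 bond at that oxygen and release a product that no longer chelates; argon keeps the electron-rich phenols and the diarylmethane CH2 from aerobic copper oxidation, and the closest known reaction type is the Chan–Lam methylation of simple phenols and carboxylic acids with MeB(OH)2 and Cu(OAc)2/pyridine, which has not been used to reverse the usual acidity-controlled order of phenol methylation.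

**Compound list**
1 | resorcinol (benzene-1,3-diol) | Oc1cccc(O)c1 | starting material
2 | 3-phenylpropanoic acid | OC(=O)CCc1ccccc1 | starting material
3 | 1-(2,4-dihydroxyphenyl)-3-phenylpropan-1-one | O=C(CCc1ccccc1)c1ccc(O)cc1O | intermediate
4 | 2-hydroxybenzyl alcohol | OCc1ccccc1O | starting material
5 | ortho-quinone methide, 6-methylidenecyclohexa-2,4-dien-1-one (transient) | C=C1C=CC=CC1=O | intermediate
6 | 1-[2,4-dihydroxy-3-(2-hydroxybenzyl)phenyl]-3-phenylpropan-1-one | O=C(CCc1ccccc1)c1ccc(O)c(Cc2ccccc2O)c1O | intermediate
7 | Cu(OAc)(C22H19O4), acetate complex of divalent copper chelated by the 2-phenolate oxygen and the ketone oxygen of 6 (pyridine ligands not drawn; transient) | CC(=O)[O-].[Cu+2].[O-]c1c(C(=O)CCc2ccccc2)ccc(O)c1Cc1ccccc1O | intermediate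
8 | 1-[4-hydroxy-3-(2-hydroxybenzyl)-2-methoxyphenyl]-3-phenylpropan-1-one | COc1c(C(=O)CCc2ccccc2)ccc(O)c1Cc1ccccc1O | target

**Step count**
Total steps: 3. Longest linear sequence: 3 (1 → 3 → 6 → 8).

**Steps most likely to fail, with fallbacks**

Step 3 (the proposed new methylation) is the riskiest. The chelated oxygen is hindered and electron-poor, so reductive elimination may be slow. Copper not held in the chelate may instead methylate the 4-OH or the benzyl-ring OH. The fallback uses known chemistry, sets out from 6 and comes back at 8. Treating 6 with benzyl bromide (2.2 equiv) and K2CO3 in acetone at reflux alkylates only the two non-chelated phenols and gives 1-{4-(benzyloxy)-3-[2-(benzyloxy)benzyl]-2-hydroxyphenyl}-3-phenylpropan-1-one F1. Forcing methylation of the remaining chelated hydroxyl with MeI and K2CO3 in DMF at 60 °C gives 1-{4-(benzyloxy)-3-[2-(benzyloxy)benzyl]-2-methoxyphenyl}-3-phenylpropan-1-one F2. Hydrogenolysis of both benzyl ethers (H2, 1 atm, Pd/C, EtOAc, rt, stopped at full debenzylation to spare the aryl ketone) returns 8.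

Step 2 may give the C5 isomer, bis-alkylation or oligomers of 4 in place of clean C3 alkylation. The fallback fixes the regiochemistry by halogenation and cross-coupling; it sets out from 3 and comes back at 6. Iodination of 3 with I2/HIO3 in aqueous ethanol at rt, which is C3-selective for chelated 2,4-dihydroxyaryl ketones, gives 1-(2,4-dihydroxy-3-iodophenyl)-3-phenylpropan-1-one F3. Negishi coupling of F3 with 2-MeOC6H4CH2ZnCl (3.5 equiv, from 2-methoxybenzyl chloride and zinc dust/LiCl) under Pd(OAc)2/SPhos in THF at 40 °C, through a zerovalent palladium cycle, gives 1-[2,4-dihydroxy-3-(2-methoxybenzyl)phenyl]-3-phenylpropan-1-one F4. Cleavage of the anisole ether with BBr3 in CH2Cl2 (−78 to 0 °C) returns 6.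

Step 1 is the least risky, but the melt can give aryl ester or diacylated by-products and a modest yield. The fallback swaps the electrophile for a nitrile (Houben–Hoesch reaction), which stops cleanly at mono-acylation; it sets out from 1 and comes back at 3. Resorcinol and 3-phenylpropanenitrile with ZnCl2 and HCl gas in diethyl ether at 0 °C precipitate 1-(2,4-dihydroxyphenyl)-3-phenylpropan-1-iminium chloride F5. Heating F5 in water at 100 °C hydrolyses it to 3.

**Further compounds**
F1 | step 3 | 1-{4-(benzyloxy)-3-[2-(benzyloxy)benzyl]-2-hydroxyphenyl}-3-phenylpropan-1-one | O=C(CCc1ccccc1)c1ccc(OCc2ccccc2)c(Cc2ccccc2OCc2ccccc2)c1O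
F2 | step 3 | 1-{4-(benzyloxy)-3-[2-(benzyloxy)benzyl]-2-methoxyphenyl}-3-phenylpropan-1-one | COc1c(C(=O)CCc2ccccc2)ccc(OCc2ccccc2)c1Cc1ccccc1OCc1ccccc1
F3 | step 2 | 1-(2,4-dihydroxy-3-iodophenyl)-3-phenylpropan-1-one | O=C(CCc1ccccc1)c1ccc(O)c(I)c1O
F4 | step 2 | 1-[2,4-dihydroxy-3-(2-methoxybenzyl)phenyl]-3-phenylpropan-1-one | COc1ccccc1Cc1c(O)ccc(C(=O)CCc2ccccc2)c1O
F5 | step 1 | 1-(2,4-dihydroxyphenyl)-3-phenylpropan-1-iminium chloride | [NH2+]=C(CCc1ccccc1)c1ccc(O)cc1O.[Cl-]
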